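**Retrosynthetic overview**
- The target is the mono-acetate of a meso triol, so it is traced back to the meso diacetate of 1-tridecanoylcyclopent-3-ene-1,2,5-triol; removing one enantiotopic acetate with a hydrolase fixes all absolute configuration.
- The meso diacetate is disconnected at the quaternary C–O bond: ketohydroxylation of the exocyclic alkene of cis-2-tridecylidenecyclopent-4-ene-1,3-diyl diacetate, anti to both acetates, gives the tertiary OH and the side-chain ketone.
- The two ring C–O bonds come from singlet-oxygen [4+2] addition across the ring diene of 6-dodecylfulvene, followed by O–O reduction and acetylation.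
- 6-Dodecylfulvene comes from cyclopentadiene (cracked dicyclopentadiene) and tridecanal; this is the only C–C bond formed.
- Rings: the cyclopentene is never built, it is the cyclopentadiene ring carried through; the only ring formed is the transient 2,3-dioxabicyclo[2.2.1]heptene endoperoxide, opened in the same flask.

Assumption: the SMILES is read as (1S,2R,5S) at ring carbons C1 (C–OH, tridecanoyl), C2 (CHOH) and C5 (CHOAc), meaning both secondary oxygens are cis to each other and to the acyl group and trans to the tertiary OH; racemic intermediates are drawn as one enantiomer.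

**Step 1**
Reactants: 1 endo-dicyclopentadiene
Product: 2 cyclopenta-1,3-diene
Conditions: neat, 170–180 °C, distil (bp 40–42 °C) into a receiver at −78 °C, use at once
Reagents that add atoms: none
Why: thermal retro-Diels–Alder cracking of the dimer into two molecules of monomer, distilled off as they form; no stereocentre is involved.

**Step 2**
Reactants: 2 cyclopenta-1,3-diene; 3 tridecanal
Product: 4 6-dodecylfulvene (5-tridecylidenecyclopenta-1,3-diene)
Conditions: 2 (2.5 equiv), pyrrolidine (1.5 equiv), MeOH, 0 °C → rt, 1 h; AcOH quench; quick filtration through silica (hexane), use promptly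
Reagents that add atoms: none
Why: amine-mediated fulvene condensation (Stone–Little variant of the Thiele fulvene synthesis): the iminium ion of 3 is attacked by cyclopentadienide and pyrrolidine is eliminated; no stereocentre is formed.

**Step 3**
Reactants: 4 6-dodecylfulvene
Product: 7 (±)-cis-2-tridecylidenecyclopent-4-ene-1,3-diyl diacetate, via endoperoxide 5 (not isolated), via cis-diol 6 (not isolated)
Conditions: O2, hν (white LED), 5,10,15,20-tetraphenylporphyrin (cat.), thiourea (1.5 equiv), CH2Cl2/MeOH 1:1, −40 °C → rt; concentrate, filter; then Ac2O, pyridine, 4-(dimethylamino)pyridine (cat.), CH2Cl2, 0 °C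
Reagents that add atoms: oxygen O=O; acetic anhydride CC(=O)OC(C)=O
Why: singlet-oxygen [4+2] cycloaddition (photooxygenation) across the s-cis ring diene is suprafacial, so both new C–O bonds are cis; thiourea present from the start cleaves only the O–O bond of the labile endoperoxide (reductive peroxide cleavage, cis retained) and acetylation caps the acid-sensitive bis-allylic diol; 5–7 are chiral but racemic because of the alkylidene geometry, which step 4 erases.

**Step 4**
Reactants: 7 (±)-cis-2-tridecylidenecyclopent-4-ene-1,3-diyl diacetate
Product: 8 meso-(1R,2r,3S)-2-hydroxy-2-tridecanoylcyclopent-4-ene-1,3-diyl diacetate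
Conditions: RuCl3·xH2O (1 mol %), 2KHSO5·KHSO4·K2SO4 (2.5 equiv), NaHCO3 (2.5 equiv), EtOAc/MeCN/H2O 6:6:1, 0 °C → rt, 10–20 min; Na2SO3 quench
Reagents that add atoms: potassium peroxymonosulfate [K+].[O-]S(=O)(=O)OO
Why: Proposed new method: RuCl3/KHSO5 ketohydroxylation is known for simple isolated alkenes but has not been asked to choose the exocyclic trisubstituted alkylidene of a skipped diene over a ring cis-alkene, nor one face flanked by two allylic acetates; RuO4 (octavalent ruthenium) formed in situ should add by [3+2] to the more electron-rich trisubstituted C=C from the face anti to both acetoxy groups (the sense of anti-selective OsO4 additions to allylic esters), and the cyclic ruthenate ester, re-oxidised by KHSO5, collapses by oxidation at the secondary carbon to the ketone while the tertiary carbon can only keep its OH, which sets the C–O bond of the quaternary carbinol trans to both acetates (the tridecanoyl group ends up cis to them) and converts both enantiomers of 7 into one meso compound; closest known reaction: RuCl3/KHSO5 ketohydroxylation of simple trisubstituted alkenes.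

**Step 5**
Reactants: 8 meso-(1R,2r,3S)-2-hydroxy-2-tridecanoylcyclopent-4-ene-1,3-diyl diacetate
Product: 9 (1S,4R,5S)-4,5-dihydroxy-5-tridecanoylcyclopent-2-en-1-yl acetate (target)
Conditions: Burkholderia cepacia lipase (Amano PS), NaH2PO4/Na2HPO4 buffer (0.1 M, pH 7.0)/MTBE, 30 °C, pH-stat (1 M NaOH), stop at 1.0 equiv base; extract at pH 7 and chromatograph promptly
Reagents that add atoms: none
Why: hydrolase-catalysed enantiotopos-selective hydrolysis of a meso diacetate (enzymatic desymmetrization, as practised on cis-3,5-diacetoxycyclopentene); by the Kazlauskas rule with the quaternary side as the large group the lipase should cleave the acetate on the (R)-configured carbinol carbon and leave the (S)-acetate, so C2 (R), C5 (S) and the formerly pseudo-asymmetric C1 (now S) are all fixed here, the mismatched second hydrolysis is slow, and the neutral work-up avoids the 1,3-acetyl migration that would erode the enantiomeric purity.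

**Compound list**
1 | endo-dicyclopentadiene (racemic) | C1C=C[C@H]2[C@@H]1[C@@H]3C[C@H]2C=C3 | starting material
2 | cyclopenta-1,3-diene | C1C=CC=C1 | intermediate
3 | tridecanal | CCCCCCCCCCCCC=O | starting material
4 | 6-dodecylfulvene (5-tridecylidenecyclopenta-1,3-diene) | CCCCCCCCCCCCC=C1C=CC=C1 | intermediate
5 | (±)-7-tridecylidene-2,3-dioxabicyclo[2.2.1]hept-5-ene | O1[C@H]2C=C[C@@H](O1)/C2=C/CCCCCCCCCCCC | intermediate
6 | (±)-cis-2-tridecylidenecyclopent-4-ene-1,3-diol | O[C@H]1C=C[C@@H](O)/C1=C/CCCCCCCCCCCC | intermediate
7 | (±)-cis-2-tridecylidenecyclopent-4-ene-1,3-diyl diacetate | CC(=O)O[C@H]1C=C[C@@H](OC(C)=O)/C1=C/CCCCCCCCCCCC | intermediate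
8 | meso-(1R,2r,3S)-2-hydroxy-2-tridecanoylcyclopent-4-ene-1,3-diyl diacetate | CCCCCCCCCCCCC(=O)[C@]1(O)[C@H](OC(C)=O)C=C[C@@H]1OC(C)=O | intermediate
9 | (1S,4R,5S)-4,5-dihydroxy-5-tridecanoylcyclopent-2-en-1-yl acetate | CCCCCCCCCCCCC(=O)[C@]1(O)[C@H](O)C=C[C@@H]1OC(C)=O | target

**Step count and risks**
Total step count: 5 (step 3 telescopes photooxygenation, peroxide reduction and acetylation without isolating 5 or 6). Longest linear sequence: 5 steps, from dicyclopentadiene 1 to 9.

The three steps most likely to fail are steps 3, 4 and 5.

For step 3, the risk is that the fulvene endoperoxide 5 rearranges before thiourea reduces it. The fallback sets out from 4 and comes back at 6. Compound 4 is photooxygenated without reductant (O2, hν, tetraphenylporphyrin, CH2Cl2, −78 °C) to 5, and Et3N is added at −78 °C to trigger a Kornblum–DeLaMare rearrangement to (±)-4-hydroxy-5-tridecylidenecyclopent-2-en-1-one F1 (E/Z mixture, drawn as the Z isomer; both isomers converge). Luche 1,2-reduction (NaBH4, CeCl3·7H2O, MeOH, −78 °C), with hydride delivered anti to the existing hydroxyl, then gives cis-diol 6, which is acetylated as in the second half of step 3; any trans isomer is removed at the stage of 7.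

For step 4 (the proposed new step), the risk is that RuO4 also attacks the ring alkene, over-oxidises the ketol or shows weaker facial control. The fallback uses known chemistry, sets out from 7 and comes back at 8. Upjohn dihydroxylation (OsO4 cat., N-methylmorpholine N-oxide, acetone/H2O, 0 °C) of the exocyclic alkene, anti to both allylic acetates, gives (±)-2-hydroxy-2-(1-hydroxytridecyl)cyclopent-4-ene-1,3-diyl diacetate F2. Parikh–Doering oxidation (SO3·pyridine, DMSO, iPr2NEt, 0 °C) of its only free secondary carbinol then gives 8; F2 is oxidised promptly to avoid acetyl migration.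

For step 5, the risk is that the acetates, which sit next to a quaternary carbon, hydrolyse slowly, or that the enzyme cleaves the other acetate and gives the antipode. The fallback sets out from 8 and comes back at 9. Brief methanolysis (K2CO3 cat., MeOH, 0 °C) gives meso-1-[(1r,2R,5S)-1,2,5-trihydroxycyclopent-3-en-1-yl]tridecan-1-one F3. This is desymmetrized in the acylative direction (vinyl acetate, immobilised hydrolase, MTBE, 30 °C), which runs in a homogeneous organic medium and gives the opposite product hand to hydrolysis for a given enzyme preference. The enzyme used is therefore the one that gave the antipode in the hydrolysis screen (or a protease such as subtilisin Carlsberg, whose preference is usually opposite to that of lipases), so that the (S)-carbinol is acetylated, giving 9.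

**Further compounds**
F1 | step 3 | (±)-4-hydroxy-5-tridecylidenecyclopent-2-en-1-one | O=C1C=C[C@@H](O)/C1=C/CCCCCCCCCCCC
F2 | step 4 | (±)-2-hydroxy-2-(1-hydroxytridecyl)cyclopent-4-ene-1,3-diyl diacetate | CCCCCCCCCCCC[C@@H](O)[C@]1(O)[C@H](OC(C)=O)C=C[C@@H]1OC(C)=O
F3 | step 5 | meso-1-[(1r,2R,5S)-1,2,5-trihydroxycyclopent-3-en-1-yl]tridecan-1-one | CCCCCCCCCCCCC(=O)[C@]1(O)[C@H](O)C=C[C@@H]1O
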